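The target is the achiral flavonol 3,5,4'-trihydroxy-8,3'-dimethoxy-7-prenyloxyflavone. In ring C the neighbouring carbons C3 (enolic OH) and C4 (C=O) both bear oxygen, so at the diol oxidation level C3–C4 is the central bond of a 1,2-diol. Cutting it gives two aldehydes still held together by C4a–C8a–O1–C2.
Retrosynthetic cuts, in order: the MOM ethers on O5 and O4'; C3–C4 (pinacol); O1–C2 (phenoxide on an α-bromo arylacetate); O7–prenyl; C4–C4a (ortho-formylation); C5–O (Baeyer–Villiger degradation of a benzoate carbon).
Forward: ring A comes from methyl 4-O-methylgallate, and ring B with C2 and C3 comes from homovanillic acid. The two are joined at O1–C2. Ring C is the only ring made; it closes last at C3–C4 as a flavan-3,4-diol and is then aromatised by oxidation.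
Stereochemistry: C2 is racemic from the bromide, and C3 and C4 are set relative to it in the ring closure. All three centres are erased on oxidation to the flavonol, so none needs control.

Key step: step 15

Remark: compounds 16 to 21 are racemates and 15 is an E/Z mixture. For 20 one enantiomer of the expected major diastereomer is drawn, and any diastereomer mixture is carried on, because the target has no stereocentre.

Step 1
Reactants: 1 methyl 3,5-dihydroxy-4-methoxybenzoate
Product: 2 methyl 3,5-bis(benzyloxy)-4-methoxybenzoate
Conditions: BnBr (2.4 equiv), K2CO3, DMF, 60 °C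
Reagents that add atoms: benzyl bromide, BrCc1ccccc1
Why: Williamson ether synthesis on the two equivalent phenols gives a single product, and benzyl is chosen because it withstands hydride, peracid and base yet leaves by hydrogenolysis before the prenyl alkene enters.

Step 2
Reactants: 2 methyl 3,5-bis(benzyloxy)-4-methoxybenzoate
Product: 3 [3,5-bis(benzyloxy)-4-methoxyphenyl]methanol
Conditions: LiAlH4, THF, 0 °C → rt; H2O/aq. NaOH work-up
Reagents that add atoms: none
Why: LiAlH4 reduction of an aryl ester to the primary benzylic alcohol is routine and leaves the aryl ethers untouched.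

Step 3
Reactants: 3 [3,5-bis(benzyloxy)-4-methoxyphenyl]methanol
Product: 4 3,5-bis(benzyloxy)-4-methoxybenzaldehyde
Conditions: activated MnO2, CH2Cl2, rt
Reagents that add atoms: none
Why: Heterogeneous MnO2 oxidation is selective for benzylic alcohols and stops at the aldehyde.

Step 4
Reactants: 4 3,5-bis(benzyloxy)-4-methoxybenzaldehyde
Product: 6 3,5-bis(benzyloxy)-4-methoxyphenol, via aryl formate 5 (not isolated)
Conditions: mCPBA, CH2Cl2, 0 °C → rt; aq. NaHCO3 wash; then K2CO3 (cat.), MeOH, rt
Reagents that add atoms: 3-chloroperoxybenzoic acid, O=C(OO)c1cccc(Cl)c1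
Why: In this Baeyer–Villiger oxidation of a donor-rich benzaldehyde the para-methoxy group makes the aryl group migrate in preference to hydride, and base-catalysed methanolysis of the resulting formate frees the phenol oxygen that becomes O5.

Step 5
Reactants: 6 3,5-bis(benzyloxy)-4-methoxyphenol
Product: 7 2,4-bis(benzyloxy)-6-hydroxy-3-methoxybenzaldehyde
Conditions: MgCl2, Et3N, (CH2O)n, MeCN, reflux; then 1 M HCl
Reagents that add atoms: paraformaldehyde (as formaldehyde), C=O
Why: Casnati–Skattebøl ortho-formylation delivers formaldehyde within the magnesium phenoxide only ortho to the free hydroxyl, and since the two ortho positions are equivalent by symmetry and the para position carries the methoxy group, only one aldehyde (the future C4 on C4a) can form.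

Step 6
Reactants: 7 2,4-bis(benzyloxy)-6-hydroxy-3-methoxybenzaldehyde
Product: 8 2,4-bis(benzyloxy)-3-methoxy-6-(methoxymethoxy)benzaldehyde
Conditions: MOMCl, i-Pr2NEt, CH2Cl2, 0 °C → reflux
Reagents that add atoms: chloromethyl methyl ether, COCCl
Why: O-alkylation with the highly reactive chloromethyl ether (MOM acetal formation) overcomes the hydrogen bond to the aldehyde on warming and marks O5 as the oxygen that stays masked until the last step.

Step 7
Reactants: 8 2,4-bis(benzyloxy)-3-methoxy-6-(methoxymethoxy)benzaldehyde
Product: 9 2,4-dihydroxy-3-methoxy-6-(methoxymethoxy)benzaldehyde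
Conditions: H2 (1 atm), Pd/C (10 wt %), EtOAc, rt
Reagents that add atoms: none
Why: Catalytic hydrogenolysis cleaves both benzyl aryl ethers at ambient pressure, whereas the aldehyde, deactivated as a vinylogous acid by three oxygen donors, is reduced far more slowly, so the reaction is stopped once two equivalents of H2 are taken up.

Step 8
Reactants: 9 2,4-dihydroxy-3-methoxy-6-(methoxymethoxy)benzaldehyde; 10 prenyl bromide (1.05 equiv)
Product: 11 2-hydroxy-3-methoxy-6-(methoxymethoxy)-4-(3-methylbut-2-enyloxy)benzaldehyde
Conditions: K2CO3 (1.1 equiv), acetone, rt → 40 °C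
Reagents that add atoms: none
Why: In this regioselective Williamson etherification the 4-hydroxyl para to the formyl group is the more acidic and is free, while the 2-hydroxyl is tied up in a hydrogen bond to the aldehyde, so one equivalent of weak base and bromide should alkylate only the future O7.

Step 9
Reactants: 12 homovanillic acid
Product: 13 methyl 2-(4-hydroxy-3-methoxyphenyl)acetate
Conditions: MeOH, H2SO4 (cat.), reflux
Reagents that add atoms: methanol, CO
Why: Fischer esterification in excess methanol converts the acid cleanly and leaves the phenol free.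

Step 10
Reactants: 13 methyl 2-(4-hydroxy-3-methoxyphenyl)acetate
Product: 14 methyl 2-[3-methoxy-4-(methoxymethoxy)phenyl]acetate
Conditions: MOMCl, i-Pr2NEt, CH2Cl2, 0 °C → rt
Reagents that add atoms: chloromethyl methyl ether, COCCl
Why: MOM acetal formation on the only acidic hydroxyl gives O4' the same protecting group as O5, so that both fall in a single final operation.

Step 11
Reactants: 14 methyl 2-[3-methoxy-4-(methoxymethoxy)phenyl]acetate
Product: 16 methyl 2-bromo-2-[3-methoxy-4-(methoxymethoxy)phenyl]acetate (racemic), via ketene silyl acetal 15 (not isolated)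
Conditions: LiN(SiMe3)2, THF, −78 °C; Me3SiCl; then NBS, −78 → 0 °C
Reagents that add atoms: N-bromosuccinimide, O=C1CCC(=O)N1Br; chlorotrimethylsilane, C[Si](C)(C)Cl
Why: Electrophilic α-bromination of the ester through its ketene silyl acetal avoids the radical or acidic conditions that would endanger the MOM group and the donor-rich ring and keeps enolate and product bromide apart, and the new stereocentre (the future C2) forms racemic because the planar acetal is attacked from either face.

Step 12
Reactants: 11 2-hydroxy-3-methoxy-6-(methoxymethoxy)-4-(3-methylbut-2-enyloxy)benzaldehyde; 16 methyl 2-bromo-2-[3-methoxy-4-(methoxymethoxy)phenyl]acetate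
Product: 17 methyl 2-[6-formyl-2-methoxy-5-(methoxymethoxy)-3-(3-methylbut-2-enyloxy)phenoxy]-2-[3-methoxy-4-(methoxymethoxy)phenyl]acetate (racemic)
Conditions: K2CO3, DMF, rt
Reagents that add atoms: none
Why: Williamson-type SN2 displacement of a doubly activated (benzylic and α-carbonyl) bromide by the only free phenol of 11 makes the O1–C2 bond with no regiochemical choice, C2 stays racemic, and weak base at room temperature holds back the intramolecular aldol of the product.

Step 13
Reactants: 17 methyl 2-[6-formyl-2-methoxy-5-(methoxymethoxy)-3-(3-methylbut-2-enyloxy)phenoxy]-2-[3-methoxy-4-(methoxymethoxy)phenyl]acetate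
Product: 18 2-[6-(hydroxymethyl)-2-methoxy-5-(methoxymethoxy)-3-(3-methylbut-2-enyloxy)phenoxy]-2-[3-methoxy-4-(methoxymethoxy)phenyl]ethanol (racemic)
Conditions: LiAlH4, THF, 0 °C; H2O/aq. NaOH work-up
Reagents that add atoms: none
Why: Exhaustive LiAlH4 reduction takes ester and aryl aldehyde together to the diol, which avoids having to stop an ester at the aldehyde stage beside a more reactive aldehyde, and MOM, aryl and prenyl ethers are inert to hydride.

Step 14
Reactants: 18 2-[6-(hydroxymethyl)-2-methoxy-5-(methoxymethoxy)-3-(3-methylbut-2-enyloxy)phenoxy]-2-[3-methoxy-4-(methoxymethoxy)phenyl]ethanol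
Product: 19 2-[6-formyl-2-methoxy-5-(methoxymethoxy)-3-(3-methylbut-2-enyloxy)phenoxy]-2-[3-methoxy-4-(methoxymethoxy)phenyl]acetaldehyde (racemic)
Conditions: Dess–Martin periodinane (2.4 equiv), NaHCO3, CH2Cl2, 0 °C → rt
Reagents that add atoms: none
Why: Dess–Martin oxidation converts primary and benzylic alcohols to aldehydes under near-neutral, non-aqueous conditions without over-oxidation, and the NaHCO3 buffer protects the acid-labile trialkoxybenzylic alcohol, the MOM groups and the easily enolised α-aryl-α-aryloxy aldehyde, which is used at once.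

Step 15
Reactants: 19 2-[6-formyl-2-methoxy-5-(methoxymethoxy)-3-(3-methylbut-2-enyloxy)phenoxy]-2-[3-methoxy-4-(methoxymethoxy)phenyl]acetaldehyde
Product: 20 rac-(2R,3S,4S)-8-methoxy-5-(methoxymethoxy)-2-[3-methoxy-4-(methoxymethoxy)phenyl]-7-(3-methylbut-2-enyloxy)chroman-3,4-diol (2,3-trans-3,4-cis flavan-3,4-diol)
Conditions: SmI2 (0.1 M in THF, 2.4 equiv, added dropwise), t-BuOH (2.5 equiv), THF (0.01 M in 19), −78 → −20 °C; then aq. NaHCO3
Reagents that add atoms: none
Why: SmI2 passes one electron to the conjugated aryl aldehyde (C4), the samarium-bound ketyl attacks the carbonyl carbon of the tethered aliphatic aldehyde (C3), and a second electron followed by protonation from t-BuOH and the work-up delivers the diol. The closest known reaction type is the SmI2-mediated intramolecular pinacol coupling of 1,6-dialdehydes, α-oxygenated ones included, to six-membered cyclic 1,2-diols. Ring C closes in the 6-exo-trig mode, the oxygen of the attacked carbonyl staying outside the new ring O1–C2–C3–C4–C4a–C8a. C3 and C4 are set relative to each other by binding of both oxygens to one trivalent samarium centre, which favours the 3,4-cis diol, and C3 is set relative to C2 by a half-chair transition state with ring B pseudo-equatorial, which favours 2,3-trans; because C2, C3 and C4 all become sp2 in step 16, any isomer mixture is usable. The selectivity that counts is chemoselectivity, since the electron must go to the aryl aldehyde and not to the α-aryloxy aldehyde, whose ketyl would expel the ring A phenoxide from C2. It is secured by the lower-lying π* orbital of the aryl aldehyde, by the chelating O5 MOM group next to it, by low temperature, and by adding the reductant slowly to dilute substrate so that it is never in excess and intermolecular coupling is suppressed.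

Step 16
Reactants: 20 rac-(2R,3S,4S)-8-methoxy-5-(methoxymethoxy)-2-[3-methoxy-4-(methoxymethoxy)phenyl]-7-(3-methylbut-2-enyloxy)chroman-3,4-diol
Product: 22 3-hydroxy-8-methoxy-5-(methoxymethoxy)-2-[3-methoxy-4-(methoxymethoxy)phenyl]-7-(3-methylbut-2-enyloxy)chromen-4-one, via chroman-3,4-dione 21 (not isolated)
Conditions: IBX (2.5 equiv), DMSO, rt
Reagents that add atoms: none
Why: IBX oxidation of a secondary 1,2-diol gives the 1,2-dicarbonyl compound without breaking the C–C bond, the dione carries a doubly activated C2–H and tautomerises spontaneously to the aromatic 3-hydroxy-4-pyranone with loss of all three stereocentres, and MOM ethers, aryl ethers and the trisubstituted alkene are inert to IBX at room temperature.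

Step 17
Reactants: 22 3-hydroxy-8-methoxy-5-(methoxymethoxy)-2-[3-methoxy-4-(methoxymethoxy)phenyl]-7-(3-methylbut-2-enyloxy)chromen-4-one
Product: 23 3,5-dihydroxy-2-(4-hydroxy-3-methoxyphenyl)-8-methoxy-7-(3-methylbut-2-enyloxy)chromen-4-one (CNP0210396.0)
Conditions: conc. HCl (cat.), MeOH–THF, rt
Reagents that add atoms: none
Why: Acid-catalysed transacetalisation removes both MOM groups because ionisation to the methoxymethyl oxocarbenium ion is far easier than ionisation of the prenyl ether to an allyl cation, the O5 acetal being further labilised by the peri carbonyl, so dilute acid in methanol at room temperature should spare the O7 prenyl ether and its alkene.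

Compound list
1 | methyl 3,5-dihydroxy-4-methoxybenzoate | COC(=O)c1cc(O)c(OC)c(O)c1 | starting material
2 | methyl 3,5-bis(benzyloxy)-4-methoxybenzoate | COC(=O)c1cc(OCc2ccccc2)c(OC)c(OCc2ccccc2)c1 | intermediate
3 | [3,5-bis(benzyloxy)-4-methoxyphenyl]methanol | OCc1cc(OCc2ccccc2)c(OC)c(OCc2ccccc2)c1 | intermediate
4 | 3,5-bis(benzyloxy)-4-methoxybenzaldehyde | O=Cc1cc(OCc2ccccc2)c(OC)c(OCc2ccccc2)c1 | intermediate
5 | 3,5-bis(benzyloxy)-4-methoxyphenyl formate (not isolated) | O=COc1cc(OCc2ccccc2)c(OC)c(OCc2ccccc2)c1 | intermediate
6 | 3,5-bis(benzyloxy)-4-methoxyphenol | Oc1cc(OCc2ccccc2)c(OC)c(OCc2ccccc2)c1 | intermediate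
7 | 2,4-bis(benzyloxy)-6-hydroxy-3-methoxybenzaldehyde | O=Cc1c(O)cc(OCc2ccccc2)c(OC)c1OCc1ccccc1 | intermediate
8 | 2,4-bis(benzyloxy)-3-methoxy-6-(methoxymethoxy)benzaldehyde | O=Cc1c(OCOC)cc(OCc2ccccc2)c(OC)c1OCc1ccccc1 | intermediate
9 | 2,4-dihydroxy-3-methoxy-6-(methoxymethoxy)benzaldehyde | O=Cc1c(OCOC)cc(O)c(OC)c1O | intermediate
10 | prenyl bromide (1-bromo-3-methylbut-2-ene) | CC(C)=CCBr | starting material
11 | 2-hydroxy-3-methoxy-6-(methoxymethoxy)-4-(3-methylbut-2-enyloxy)benzaldehyde | O=Cc1c(OCOC)cc(OCC=C(C)C)c(OC)c1O | intermediate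
12 | homovanillic acid, 2-(4-hydroxy-3-methoxyphenyl)acetic acid | COc1cc(CC(=O)O)ccc1O | starting material
13 | methyl 2-(4-hydroxy-3-methoxyphenyl)acetate | COC(=O)Cc1ccc(O)c(OC)c1 | intermediate
14 | methyl 2-[3-methoxy-4-(methoxymethoxy)phenyl]acetate | COCOc1ccc(CC(=O)OC)cc1OC | intermediate
15 | {1-methoxy-2-[3-methoxy-4-(methoxymethoxy)phenyl]ethenyl}oxy(trimethyl)silane, E/Z mixture (not isolated) | COCOc1ccc(C=C(OC)O[Si](C)(C)C)cc1OC | intermediate
16 | methyl 2-bromo-2-[3-methoxy-4-(methoxymethoxy)phenyl]acetate, racemic | COCOc1ccc(C(Br)C(=O)OC)cc1OC | intermediate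
17 | methyl 2-[6-formyl-2-methoxy-5-(methoxymethoxy)-3-(3-methylbut-2-enyloxy)phenoxy]-2-[3-methoxy-4-(methoxymethoxy)phenyl]acetate, racemic | COC(=O)C(Oc1c(OC)c(OCC=C(C)C)cc(OCOC)c1C=O)c1ccc(OCOC)c(OC)c1 | intermediate
18 | 2-[6-(hydroxymethyl)-2-methoxy-5-(methoxymethoxy)-3-(3-methylbut-2-enyloxy)phenoxy]-2-[3-methoxy-4-(methoxymethoxy)phenyl]ethanol, racemic | OCC(Oc1c(OC)c(OCC=C(C)C)cc(OCOC)c1CO)c1ccc(OCOC)c(OC)c1 | intermediate
19 | 2-[6-formyl-2-methoxy-5-(methoxymethoxy)-3-(3-methylbut-2-enyloxy)phenoxy]-2-[3-methoxy-4-(methoxymethoxy)phenyl]acetaldehyde, racemic | O=CC(Oc1c(OC)c(OCC=C(C)C)cc(OCOC)c1C=O)c1ccc(OCOC)c(OC)c1 | intermediate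
20 | rac-(2R,3S,4S)-8-methoxy-5-(methoxymethoxy)-2-[3-methoxy-4-(methoxymethoxy)phenyl]-7-(3-methylbut-2-enyloxy)chroman-3,4-diol, one enantiomer drawn | O[C@H]1c2c(OCOC)cc(OCC=C(C)C)c(OC)c2O[C@H](c2ccc(OCOC)c(OC)c2)[C@H]1O | intermediate
21 | 8-methoxy-5-(methoxymethoxy)-2-[3-methoxy-4-(methoxymethoxy)phenyl]-7-(3-methylbut-2-enyloxy)chroman-3,4-dione, racemic (not isolated) | O=C1c2c(OCOC)cc(OCC=C(C)C)c(OC)c2OC(c2ccc(OCOC)c(OC)c2)C1=O | intermediate
22 | 3-hydroxy-8-methoxy-5-(methoxymethoxy)-2-[3-methoxy-4-(methoxymethoxy)phenyl]-7-(3-methylbut-2-enyloxy)chromen-4-one | COCOc1ccc(-c2oc3c(OC)c(OCC=C(C)C)cc(OCOC)c3c(=O)c2O)cc1OC | intermediate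
23 | 3,5-dihydroxy-2-(4-hydroxy-3-methoxyphenyl)-8-methoxy-7-(3-methylbut-2-enyloxy)chromen-4-one (CNP0210396.0) | COc1cc(-c2oc3c(OC)c(OCC=C(C)C)cc(O)c3c(=O)c2O)ccc1O | target

Total step count: 17. Longest linear sequence: 14 steps (steps 1 to 8, then 12 to 17).

Steps most likely to fail

1. Step 15 (pinacol closure).
What may go wrong: electron transfer to the α-aryloxy aldehyde followed by expulsion of the ring A phenoxide from C2; plain reduction of the aryl aldehyde to the benzylic alcohol; or intermolecular coupling.
Fallback: ring C is built instead by the Algar–Flynn–Oyamada route, which closes O1–C2 and never places a radical or an anion next to the C2–O1 bond. It sets out from 11. MeMgBr (2.2 equiv, THF, 0 °C) should give the benzylic carbinol F1, and activated MnO2 (CH2Cl2, rt) the 2-hydroxyacetophenone F2. Claisen–Schmidt condensation with commercial 3-methoxy-4-(methoxymethoxy)benzaldehyde (KOH, EtOH, rt) should give the (E)-2'-hydroxychalcone F3. Cold alkaline H2O2 (NaOH, MeOH, 0 °C) should then epoxidise, cyclise and oxidise the chalcone, so that the fallback comes back to the route at 22.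

2. Step 14 (double oxidation to the dialdehyde).
What may go wrong: acid-triggered ionisation of the trialkoxybenzylic alcohol of 18; enolisation of the new aldehyde followed by intramolecular aldol addition to the aryl aldehyde; or lactol formation and over-oxidation.
Fallback: the reduction and re-oxidation detour is replaced by masking, which bypasses steps 13 and 14. It sets out from 17. HC(OMe)3 with pyridinium p-toluenesulfonate in MeOH should convert only the aryl aldehyde and give the dimethyl acetal ester F4. i-Bu2AlH (1.1 equiv, toluene, −78 °C) should stop at the aldehyde stage, because an α-alkoxy ester forms a chelated tetrahedral aluminate, and give the acetal aldehyde F5. The very labile acetal on donor-rich ring A is then hydrolysed with pyridinium p-toluenesulfonate in aqueous acetone at rt, conditions under which the MOM ethers should survive, and the fallback comes back at 19.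

3. Step 16 (double oxidation and aromatisation).
What may go wrong: glycol cleavage of the C3–C4 bond just made; ionisation of the C4 carbinol; or further oxidation of the flavonol enol by excess oxidant.
Fallback: the two carbinols are handled one at a time by mechanisms that cannot break the C3–C4 bond. It sets out from 20. A limited charge of the Parikh–Doering reagent (SO3·pyridine, DMSO, Et3N, CH2Cl2, 0 °C) should give the conjugated ketol, since either first-formed ketol equilibrates through the enediol to the trans-dihydroflavonol F6. This is then dehydrogenated through its enolate with alkaline H2O2 (NaOH, MeOH, rt), the closing stage of the Algar–Flynn–Oyamada reaction, and the fallback comes back at 22.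

Further compounds
F1 | step 15 | 1-[2-hydroxy-3-methoxy-6-(methoxymethoxy)-4-(3-methylbut-2-enyloxy)phenyl]ethanol, racemic | CC(O)c1c(OCOC)cc(OCC=C(C)C)c(OC)c1O
F2 | step 15 | 1-[2-hydroxy-3-methoxy-6-(methoxymethoxy)-4-(3-methylbut-2-enyloxy)phenyl]ethanone | CC(=O)c1c(OCOC)cc(OCC=C(C)C)c(OC)c1O
F3 | step 15 | (E)-1-[2-hydroxy-3-methoxy-6-(methoxymethoxy)-4-(3-methylbut-2-enyloxy)phenyl]-3-[3-methoxy-4-(methoxymethoxy)phenyl]prop-2-en-1-one | COCOc1ccc(/C=C/C(=O)c2c(OCOC)cc(OCC=C(C)C)c(OC)c2O)cc1OC
F4 | step 14 | methyl 2-[6-(dimethoxymethyl)-2-methoxy-5-(methoxymethoxy)-3-(3-methylbut-2-enyloxy)phenoxy]-2-[3-methoxy-4-(methoxymethoxy)phenyl]acetate, racemic | COC(=O)C(Oc1c(OC)c(OCC=C(C)C)cc(OCOC)c1C(OC)OC)c1ccc(OCOC)c(OC)c1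
F5 | step 14 | 2-[6-(dimethoxymethyl)-2-methoxy-5-(methoxymethoxy)-3-(3-methylbut-2-enyloxy)phenoxy]-2-[3-methoxy-4-(methoxymethoxy)phenyl]acetaldehyde, racemic | O=CC(Oc1c(OC)c(OCC=C(C)C)cc(OCOC)c1C(OC)OC)c1ccc(OCOC)c(OC)c1
F6 | step 16 | rac-(2R,3R)-3-hydroxy-8-methoxy-5-(methoxymethoxy)-2-[3-methoxy-4-(methoxymethoxy)phenyl]-7-(3-methylbut-2-enyloxy)chroman-4-one, one enantiomer drawn | O=C1c2c(OCOC)cc(OCC=C(C)C)c(OC)c2O[C@H](c2ccc(OCOC)c(OC)c2)[C@H]1O
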